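## The problem

Compound 16 is a (3R)-isoflavanone. A 7-hydroxychroman-4-one (rings A and C) is joined at C3 to a pentasubstituted ring B with hydroxyls at C2' and C3', a methoxy group at C4' and a prenyl group at C5'. Only ring C has to be built, and it holds the single stereocentre, C3, which is tertiary, benzylic to ring B and alpha to the C4 ketone. No second stereocentre can relay configuration to C3, so a chiral reagent or catalyst must set it. Its hydrogen is acidic, so it should be set late and then kept away from base and hot acid. The prenyl group excludes hydrogenolysis, electrophilic oxidants and strong protic acid; the catechol excludes oxidants; the five contiguous substituents of ring B demand regiocontrol in every aromatic substitution. Two features open a short route. First, C3 and C4 are both formyl carbons in simple precursors (a ring B benzaldehyde and a ring A salicylaldehyde). Second, the C2' hydroxyl is ortho to C1', so C3 can be unmasked as the exocyclic carbon of an ortho-quinone methide of ring B. With the ring A phenol oxygen already tied to C2, an acyl anion equivalent at C4 can close ring C by forming C3–C4.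

## Retrosynthesis

**16 from 15.** The last cut removes the two methoxymethyl (MOM) ethers at O7 and O3'. These are the two phenols that would spoil the ring closure: a free 7-hydroxyl is para to the formyl group and would turn the aldehyde into a vinylogous carboxylate, and a free 3'-hydroxyl would expose a catechol to base. Benzyl ethers would need hydrogenolysis (prenyl), silyl ethers would not survive the hydroxide, ylide and phenoxide steps, and allyl ethers here would clash with the temporary allyl group at O2' and with the palladium coupling. The forward step must be an acetal cleavage mild enough not to enolise C3.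

**15 from 13 through 14.** The C3–C4 bond is cut. The neighbouring cuts are weaker here: C4–C4a means acylating ring A under acid with open regiochemistry, O1–C2 puts the stereocentre into a proton transfer, and C3–C1' is an enolate arylation under racemising base. Cutting C3–C4 removes ring C and the stereocentre together. Precursor 13 is an acyclic ether of two benzaldehyde-derived halves and may be racemic, because its stereocentre disappears in the quinone methide 14. The forward reaction needs umpolung of the ring A aldehyde, formation of 14 under weak base, and a chiral carbene to choose the face of C3.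

**13 from 10 and 11.** The C3–S bond and the allyl–O2' bond are cut. A sulfone is the quinone methide precursor of choice: it is stable to storage, and a weak base expels it once the ortho phenol is free. A benzylic halide or ester on so electron-rich a ring would ionise on its own. Both cuts answer to the same reagent, the sulfinate 11, which scavenges the allyl group under palladium catalysis and captures the benzylic cation. The forward step must leave the MOM ethers intact.

**10 from 7 and 9.** The O1–C2 bond is cut, which divides the molecule into two halves of similar size. Cutting C2–C3 instead would need an aryloxymethyl anion; an alpha-halo ketone route would need a ring B acetophenone and a ketone reduction beside a free aldehyde. The forward step asks the phenoxide of 9 to attack the unsubstituted carbon of oxirane 7. The 2'-oxygen of 7 must be masked so that it does not open the oxirane itself.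

**7 from 6, and 9 from 8.** The oxirane is cut at C2–C3 and C–O: C2 arrives as the methylene of a sulfur ylide on the formyl group of 6. Compound 9 comes from 8 by protecting the hydroxyl that is not hydrogen-bonded to the formyl group.

**6 from 5, 5 from 3 and 4, 3 from 2, 2 from 1.** The cuts are O2'–allyl, C5'–prenyl, C5'–Br and O3'–MOM. Compound 1 already has the three oxygens and the future C3 in place. The order is chosen for selectivity:
- MOM goes on O3 first, through the dianion.
- The free 2-hydroxyl then directs bromination to its para position, C5.
- The coupling with 4 is run on the free phenol, so the formyl group is deactivated as a phenoxide and no aryl allyl ether is exposed to palladium.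
- The allyl group goes on O2 last.

## Roads not taken

**Alternative 1:** The C3–H and C4=O pair is traced back to the cis-fused C3–C4 epoxide A1 of the isoflav-3-ene A2. The forward key step is enantioselective epoxidation with Mn(salen)Cl (trivalent manganese) and a terminal oxidant, followed by a Meinwald rearrangement in which the C4 hydrogen moves to C3.
- Merits: 2H-chromenes are among the best substrates for this epoxidation. The hydride can reach C3 only from the face opposite the oxygen, so the transfer of configuration is stereospecific.
- Weak points: the oxidant would attack a prenyl group, so the side chain must travel as allyl and be converted later by cross-metathesis. O7 needs an electron-withdrawing carbonate to steer epoxide opening to C3, and opening at C4 or proton loss from C2 still compete. The ketone is formed in the presence of a Lewis acid that can enolise it. Building A2 takes several steps, and rearrangement, metathesis and two kinds of deprotection follow the key step.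
- Comparison: the enantio-determining step of this road is established chemistry on its substrate class, which the chosen plan cannot claim. The chosen plan offers instead no oxidant, a prenyl group carried from step 3, and a stereocentre made together with the ketone and followed by one step only.

**Alternative 2:** The C4–C4a bond is cut. The acid A4, activated as acid chloride or mixed anhydride, acylates ring A para to the silyloxy group and gives the tris-silyl ether A3. The C3 centre would come earlier from enzymatic desymmetrisation of a prochiral precursor of A4.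
- Merits: enzyme desymmetrisations are reliable and scalable, and no step is new.
- Weak points: an activated alpha-aryl acid loses configuration easily, through a ketene or by enolisation under Lewis acid. The acylation site on ring A is not secured (para or ortho to the silyloxy group). Acid strong enough for acylation endangers the prenyl group and the silyl ethers. The sequence to A4 is long.
- Comparison: the stereocontrol element is better precedented than in the chosen plan. However, the centre is made many steps before the end and must pass through the step most likely to destroy it. The chosen plan buys ring A with the C4–C4a bond already in place (compound 8), so regiochemistry is no question, and makes the centre in the ring-closing step under weak base.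

**Alternative 3:** The O1–C2 bond is cut. The ring A phenol of enone A6 adds to the terminal methylene under a chiral bifunctional base, and the resulting enol is protonated enantioselectively at C3 to give the tri-MOM ether A5.
- Merits: the racemic version is the classical isoflavanone closure, ring B can stay fully protected, and no quinone methide is needed. In precedent for the ring closure itself, this road is at least as good as the chosen one.
- Weak points: the stereocentre arises in a proton transfer after the bond-forming event, on an enol not covalently bound to the catalyst. Such enones cyclise quickly without catalyst, which gives racemic background. The catalyst is a soluble base acting on a product with an acidic C3–H, so the reaction conditions are racemisation conditions. The deoxybenzoin behind A6 needs an acylation of its own.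
- Comparison: both plans share the base-labile product. The chosen plan sets the configuration in a C–C bond formation inside a covalently bound catalyst–substrate intermediate, and its base can be a weak, insoluble carbonate.

Key step: step 9

Remark: atoms are numbered as in the isoflavanone (O1, C2, C3, C4 in ring C; ring A is the benzo ring, ring B the 3-aryl group). The stereodescriptor of the target corresponds to (3R), with priorities C4 > C2 > C1' > H.
Remark: IPent is 1,3-bis[2,6-di(pentan-3-yl)phenyl]imidazol-2-ylidene; Tol is 4-methylphenyl; MOM is methoxymethyl.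

## Route

Step 1
Reactants: 1 2,3-dihydroxy-4-methoxybenzaldehyde
Product: 2 2-hydroxy-4-methoxy-3-(methoxymethoxy)benzaldehyde
Conditions: NaH (2.2 equiv), DMF, 0 °C; MOMCl (1.0 equiv), 0 °C to rt
Reagents that add atoms: chloromethyl methyl ether, COCCl
Why: Regioselective mono-O-alkylation of a catechol dianion (Williamson type): the 2-phenoxide is delocalised into the formyl group and held in a sodium chelate, so one equivalent of electrophile should go to the more basic 3-phenoxide.

Step 2
Reactants: 2 2-hydroxy-4-methoxy-3-(methoxymethoxy)benzaldehyde
Product: 3 5-bromo-2-hydroxy-4-methoxy-3-(methoxymethoxy)benzaldehyde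
Conditions: NBS (1.05 equiv), MeCN, 0 °C
Reagents that add atoms: N-bromosuccinimide, O=C1CCC(=O)N1Br
Why: Electrophilic aromatic bromination; C5 is para to the free hydroxyl, ortho to the methoxy group and meta to the formyl group, whereas C6 is ortho to the formyl group, so all directing effects converge on C5. NBS avoids a build-up of HBr that could cleave the MOM ether.

Step 3
Reactants: 3 5-bromo-2-hydroxy-4-methoxy-3-(methoxymethoxy)benzaldehyde; 4 prenylboronic acid pinacol ester
Product: 5 2-hydroxy-4-methoxy-3-(methoxymethoxy)-5-(3-methylbut-2-en-1-yl)benzaldehyde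
Conditions: PdCl2(IPent)(3-chloropyridine) (2 mol %), KOH (5 M aq), THF, 65 °C
Reagents that add atoms: none
Why: Suzuki–Miyaura coupling of an allylic boronate; with this bulky carbene ligand on palladium the reductive elimination is known to take place at the unsubstituted alpha carbon and give the linear prenyl arene. Under hydroxide the substrate is a phenoxide, which makes the formyl group a vinylogous carboxylate and should suppress its uncatalysed allylboration by 4.

Step 4
Reactants: 5 2-hydroxy-4-methoxy-3-(methoxymethoxy)-5-(3-methylbut-2-en-1-yl)benzaldehyde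
Product: 6 4-methoxy-3-(methoxymethoxy)-5-(3-methylbut-2-en-1-yl)-2-(prop-2-en-1-yloxy)benzaldehyde
Conditions: allyl bromide, K2CO3, DMF, 50 °C
Reagents that add atoms: allyl bromide, C=CCBr
Why: Williamson etherification of the remaining phenol; allyl survives the ylide and the phenoxide opening and is later removed by zerovalent palladium with the sulfinate that is needed anyway. Placing it after step 3 keeps an aryl allyl ether out of the cross-coupling.

Step 5
Reactants: 6 4-methoxy-3-(methoxymethoxy)-5-(3-methylbut-2-en-1-yl)-2-(prop-2-en-1-yloxy)benzaldehyde
Product: 7 racemic 2-[4-methoxy-3-(methoxymethoxy)-5-(3-methylbut-2-en-1-yl)-2-(prop-2-en-1-yloxy)phenyl]oxirane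
Conditions: Me3S+ I−, KOt-Bu, DMSO–THF, 0 °C to rt; used without chromatography
Reagents that add atoms: trimethylsulfonium iodide, C[S+](C)C.[I-]
Why: Corey–Chaykovsky epoxidation of a non-enolisable aldehyde; the ylide methylene becomes C2. The new stereocentre is formed racemic, which is acceptable because it is erased in the quinone methide of step 9.

Step 6
Reactants: 8 2,4-dihydroxybenzaldehyde
Product: 9 2-hydroxy-4-(methoxymethoxy)benzaldehyde
Conditions: MOMCl (1.05 equiv), K2CO3, acetone, 0 °C to rt
Reagents that add atoms: chloromethyl methyl ether, COCCl
Why: Williamson-type etherification; the 2-hydroxyl is locked in a hydrogen bond to the formyl group, so the more acidic and more accessible 4-hydroxyl should react alone.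

Step 7
Reactants: 7 racemic 2-[4-methoxy-3-(methoxymethoxy)-5-(3-methylbut-2-en-1-yl)-2-(prop-2-en-1-yloxy)phenyl]oxirane; 9 2-hydroxy-4-(methoxymethoxy)benzaldehyde
Product: 10 racemic 2-{2-hydroxy-2-[4-methoxy-3-(methoxymethoxy)-5-(3-methylbut-2-en-1-yl)-2-(prop-2-en-1-yloxy)phenyl]ethoxy}-4-(methoxymethoxy)benzaldehyde
Conditions: K2CO3 (0.2 equiv), DMF, 80 °C
Reagents that add atoms: none
Why: Base-catalysed SN2 opening of a monosubstituted aryl oxirane by a phenoxide, which without Lewis or Brønsted acid should go to the unsubstituted carbon and form O1–C2; the alkoxide formed deprotonates the next phenol, so the base is catalytic. The allyl group keeps the 2'-oxygen from opening the oxirane.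

Step 8
Reactants: 10 racemic 2-{2-hydroxy-2-[4-methoxy-3-(methoxymethoxy)-5-(3-methylbut-2-en-1-yl)-2-(prop-2-en-1-yloxy)phenyl]ethoxy}-4-(methoxymethoxy)benzaldehyde; 11 sodium p-toluenesulfinate
Product: 13 racemic 2-{2-[2-hydroxy-4-methoxy-3-(methoxymethoxy)-5-(3-methylbut-2-en-1-yl)phenyl]-2-[(4-methylphenyl)sulfonyl]ethoxy}-4-(methoxymethoxy)benzaldehyde, via deallylated diol 12 (not isolated)
Conditions: TolSO2H (3 equiv, freshly liberated from 11 with 1 M HCl), Pd(PPh3)4 (5 mol %), CH2Cl2, 0 °C to rt; work-up at pH 7
Reagents that add atoms: none
Why: Two known reactions share one reagent: zerovalent palladium ionises the aryl allyl ether and sulfinate captures the allyl complex (Tsuji–Trost-type deallylation), giving 12. The sulfinic acid then exchanges the benzylic hydroxyl of 12 for sulfinate by an SN1-type substitution through the cation stabilised by the ortho hydroxyl and the para methoxy group, the usual way to 2-(1-sulfonylalkyl)phenols; the new centre is racemic and is erased in step 9.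

Step 9
Reactants: 13 racemic 2-{2-[2-hydroxy-4-methoxy-3-(methoxymethoxy)-5-(3-methylbut-2-en-1-yl)phenyl]-2-[(4-methylphenyl)sulfonyl]ethoxy}-4-(methoxymethoxy)benzaldehyde
Product: 15 (3R)-3-[2-hydroxy-4-methoxy-3-(methoxymethoxy)-5-(3-methylbut-2-en-1-yl)phenyl]-7-(methoxymethoxy)-2,3-dihydro-4H-chromen-4-one, via ortho-quinone methide 14 (not isolated)
Conditions: aminoindanol-derived N-C6F5 triazolium tetrafluoroborate, single enantiomer (20 mol %), K2CO3 (powdered, 1.2 equiv), 4 Å MS, toluene, 0 °C; AcOH quench
Reagents that add atoms: none
Why: Proposed new method: carbonate deprotonates the 2'-phenol of 13 and sulfinate leaves (E1cB) to give the ortho-quinone methide 14, whose exocyclic carbon is the future C3, while the triazolylidene adds to the ring A aldehyde and proton transfer gives the nucleophilic Breslow enaminol at the future C4. The enaminol carbon attacks the exocyclic carbon of 14 in a 6-exo-trig closure that forms C3–C4, closes ring C and rearomatises ring B to the 2'-phenoxide; proton transfer and loss of the carbene then give the C4 ketone. The closest known reaction types are the enantioselective intramolecular Stetter reaction of O-tethered salicylaldehydes to 3-substituted chroman-4-ones with this family of triazolium salts, and intermolecular carbene-catalysed acyl anion additions to quinone methides generated in situ; an intramolecular enantioselective version onto an ortho-quinone methide has not been shown. The O1–C2 tether is that of the classical chromanone substrate, so the quinone methide simply takes the place of the enoate acceptor. The C3 stereocentre is set in the C–C bond-forming event by the chiral carbene bound at C4, which differentiates the two faces of the exocyclic double bond of 14 (expected E); the stereocentre of racemic 13 is erased in 14, so both enantiomers of 13 converge. Which catalyst enantiomer leads to (R) must be established by experiment, and both are available. The step needs C–C bond formation to outrun tautomerisation of 14 to a styryl enol ether and needs the product not to enolise: the free 2'-phenol lets an insoluble weak base trigger sulfinate loss at 0 °C, return of sulfinate keeps the stationary concentration of 14 low, and the reaction is quenched with acetic acid as soon as 13 is consumed.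

Step 10
Reactants: 15 (3R)-3-[2-hydroxy-4-methoxy-3-(methoxymethoxy)-5-(3-methylbut-2-en-1-yl)phenyl]-7-(methoxymethoxy)-2,3-dihydro-4H-chromen-4-one
Product: 16 (3R)-3-[2,3-dihydroxy-4-methoxy-5-(3-methylbut-2-en-1-yl)phenyl]-7-hydroxy-2,3-dihydro-4H-chromen-4-one
Conditions: NaHSO4·SiO2, CH2Cl2, rt
Reagents that add atoms: none
Why: Acid-catalysed cleavage of phenolic MOM acetals on a solid acid in an aprotic solvent, chosen to keep acid-catalysed enolisation at C3 to a minimum. The prenyl group is not ortho to a free hydroxyl and therefore cannot cyclise to a chroman.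

## Compound list

1 | 2,3-dihydroxy-4-methoxybenzaldehyde | COc1ccc(C=O)c(O)c1O | starting material
2 | 2-hydroxy-4-methoxy-3-(methoxymethoxy)benzaldehyde | COc1ccc(C=O)c(O)c1OCOC | intermediate
3 | 5-bromo-2-hydroxy-4-methoxy-3-(methoxymethoxy)benzaldehyde | COc1c(Br)cc(C=O)c(O)c1OCOC | intermediate
4 | prenylboronic acid pinacol ester, 4,4,5,5-tetramethyl-2-(3-methylbut-2-en-1-yl)-1,3,2-dioxaborolane | CC(C)=CCB1OC(C)(C)C(C)(C)O1 | starting material
5 | 2-hydroxy-4-methoxy-3-(methoxymethoxy)-5-(3-methylbut-2-en-1-yl)benzaldehyde | COc1c(CC=C(C)C)cc(C=O)c(O)c1OCOC | intermediate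
6 | 4-methoxy-3-(methoxymethoxy)-5-(3-methylbut-2-en-1-yl)-2-(prop-2-en-1-yloxy)benzaldehyde | COc1c(CC=C(C)C)cc(C=O)c(OCC=C)c1OCOC | intermediate
7 | racemic 2-[4-methoxy-3-(methoxymethoxy)-5-(3-methylbut-2-en-1-yl)-2-(prop-2-en-1-yloxy)phenyl]oxirane | COc1c(CC=C(C)C)cc(C2CO2)c(OCC=C)c1OCOC | intermediate
8 | 2,4-dihydroxybenzaldehyde | O=Cc1ccc(O)cc1O | starting material
9 | 2-hydroxy-4-(methoxymethoxy)benzaldehyde | O=Cc1ccc(OCOC)cc1O | intermediate
10 | racemic 2-{2-hydroxy-2-[4-methoxy-3-(methoxymethoxy)-5-(3-methylbut-2-en-1-yl)-2-(prop-2-en-1-yloxy)phenyl]ethoxy}-4-(methoxymethoxy)benzaldehyde | O=Cc1ccc(OCOC)cc1OCC(O)c1cc(CC=C(C)C)c(OC)c(OCOC)c1OCC=C | intermediate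
11 | sodium p-toluenesulfinate | Cc1ccc(S(=O)[O-])cc1.[Na+] | starting material
12 | racemic 2-{2-hydroxy-2-[2-hydroxy-4-methoxy-3-(methoxymethoxy)-5-(3-methylbut-2-en-1-yl)phenyl]ethoxy}-4-(methoxymethoxy)benzaldehyde (not isolated) | O=Cc1ccc(OCOC)cc1OCC(O)c1cc(CC=C(C)C)c(OC)c(OCOC)c1O | intermediate
13 | racemic 2-{2-[2-hydroxy-4-methoxy-3-(methoxymethoxy)-5-(3-methylbut-2-en-1-yl)phenyl]-2-[(4-methylphenyl)sulfonyl]ethoxy}-4-(methoxymethoxy)benzaldehyde | O=Cc1ccc(OCOC)cc1OCC(c1cc(CC=C(C)C)c(OC)c(OCOC)c1O)S(=O)(=O)c1ccc(C)cc1 | intermediate
14 | (E)-2-{2-[4-methoxy-5-(methoxymethoxy)-3-(3-methylbut-2-en-1-yl)-6-oxocyclohexa-2,4-dien-1-ylidene]ethoxy}-4-(methoxymethoxy)benzaldehyde, the ortho-quinone methide of ring B (not isolated) | O=Cc1ccc(OCOC)cc1OC/C=C1\C=C(CC=C(C)C)C(OC)=C(OCOC)C1=O | intermediate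
15 | (3R)-3-[2-hydroxy-4-methoxy-3-(methoxymethoxy)-5-(3-methylbut-2-en-1-yl)phenyl]-7-(methoxymethoxy)-2,3-dihydro-4H-chromen-4-one | COc1c(CC=C(C)C)cc([C@@H]2COc3cc(OCOC)ccc3C2=O)c(O)c1OCOC | intermediate
16 | (3R)-3-[2,3-dihydroxy-4-methoxy-5-(3-methylbut-2-en-1-yl)phenyl]-7-hydroxy-2,3-dihydro-4H-chromen-4-one | COc1c(CC=C(C)C)cc([C@@H]2COc3cc(O)ccc3C2=O)c(O)c1O | target

## Step count and risks

Total: 10 steps. Longest linear sequence: 9 steps (steps 1 to 5 and 7 to 10); step 6 is a one-step side branch.

**Step 9 (proposed new method, key step).**
- Tautomerisation of the quinone methide by proton loss at C2, or base-induced loss of the ring A phenoxide from 13, would drain the acceptor.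
- Carbene addition to the electron-rich, ortho-substituted aldehyde may be slow, which would let oligomerisation of the quinone methide take over.
- Facial selectivity at C3 may be poor.
- The product may enolise under carbonate or through its own 2'-phenoxide, with loss of enantiopurity.

Fallback with known chemistry, from 10 back to 15:
1. Dess–Martin periodinane oxidises the benzylic alcohol of 10 to the keto aldehyde F1.
2. An achiral triazolium salt with a weak base closes it by the known carbene-catalysed intramolecular crossed benzoin reaction of 2-(2-aryl-2-oxoethoxy)benzaldehydes, giving the racemic 3-aryl-3-hydroxychroman-4-one F2.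
3. SmI2 in THF–MeOH removes the tertiary alpha-hydroxyl and gives the racemic 2'-O-allyl isoflavanone F3.
4. Pd(PPh3)4 with 11 removes the allyl group and gives racemic 15, F4.
5. Chromatography on a chiral stationary phase separates 15 from its (S)-enantiomer F5, which is re-equilibrated to F4 with a little amine base and recycled.

**Step 8.**
- The sulfinic acid may cleave the MOM ethers.
- The benzylic cation may lose a proton from C2 towards an enol ether.
- Sulfinate may be expelled again during a basic work-up.

Fallback, from 10 back to 13, avoiding protic acid: MsCl and Et3N at low temperature convert 10 into the benzylic chloride F6. Compound 11 in DMF displaces chloride and gives the 2'-O-allyl sulfone F7. Pd(PPh3)4 with PhSiH3 as a neutral allyl acceptor then gives 13.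

**Step 7.**
- The very electron-rich aryl group may divert the opening to the benzylic carbon.
- The oxirane may rearrange to an arylacetaldehyde on heating.
- The hydrogen-bonded phenoxide of 9 may attack slowly.

Fallback, from 6 back to 10, with only one electrophilic carbon available:
1. Chloromethyllithium (ICH2Cl, MeLi·LiBr, THF, −78 °C) adds to 6 and gives the chlorohydrin F8.
2. TBSCl and imidazole give its silyl ether F9.
3. Compound 9 with Cs2CO3 and NaI in DMF displaces the primary chloride and gives the silyl-protected ether F10.
4. TBAF at 0 °C gives 10.

**Step 3.**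
- Coupling at the gamma carbon would give the 1,1-dimethylallyl isomer.
- Allylboration of the formyl group by 4 may compete.
- Oxidative addition into the electron-rich phenoxide bromide may be slow.

Fallback, from 3 back to 5: Stille coupling of 3 with allyltributylstannane and Pd(PPh3)4 in toluene gives the 5-allyl aldehyde F11. This reagent has no regiochemical ambiguity and does not add to aldehydes without a Lewis acid. Cross-metathesis with 2-methylbut-2-ene and the second-generation Grubbs catalyst RuCl2(=CHPh)(H2IMes)(PCy3) then gives 5.

**Step 10.**
- Acid-catalysed enolisation at C3 may erode enantiopurity.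
- The 7-O-MOM group, deactivated by the para carbonyl, may cleave slowly and tempt longer exposure.
- The prenyl double bond may be hydrated.

Fallback, from 15 to 16: the deprotection is treated as not stereoretentive and enantiomer purification is moved to the very end. Compound 16 is separated on a chiral stationary phase, and the unwanted enantiomer is re-equilibrated under inert gas with a weak base and recycled. No new compound arises (F0).

## Further compounds

F1 | step 9 | 2-{2-[4-methoxy-3-(methoxymethoxy)-5-(3-methylbut-2-en-1-yl)-2-(prop-2-en-1-yloxy)phenyl]-2-oxoethoxy}-4-(methoxymethoxy)benzaldehyde | O=Cc1ccc(OCOC)cc1OCC(=O)c1cc(CC=C(C)C)c(OC)c(OCOC)c1OCC=C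
F2 | step 9 | racemic 3-hydroxy-3-[4-methoxy-3-(methoxymethoxy)-5-(3-methylbut-2-en-1-yl)-2-(prop-2-en-1-yloxy)phenyl]-7-(methoxymethoxy)-2,3-dihydro-4H-chromen-4-one | COc1c(CC=C(C)C)cc(C2(O)COc3cc(OCOC)ccc3C2=O)c(OCC=C)c1OCOC
F3 | step 9 | racemic 3-[4-methoxy-3-(methoxymethoxy)-5-(3-methylbut-2-en-1-yl)-2-(prop-2-en-1-yloxy)phenyl]-7-(methoxymethoxy)-2,3-dihydro-4H-chromen-4-one | COc1c(CC=C(C)C)cc(C2COc3cc(OCOC)ccc3C2=O)c(OCC=C)c1OCOC
F4 | step 9 | racemic 3-[2-hydroxy-4-methoxy-3-(methoxymethoxy)-5-(3-methylbut-2-en-1-yl)phenyl]-7-(methoxymethoxy)-2,3-dihydro-4H-chromen-4-one | COc1c(CC=C(C)C)cc(C2COc3cc(OCOC)ccc3C2=O)c(O)c1OCOC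
F5 | step 9 | (3S)-3-[2-hydroxy-4-methoxy-3-(methoxymethoxy)-5-(3-methylbut-2-en-1-yl)phenyl]-7-(methoxymethoxy)-2,3-dihydro-4H-chromen-4-one | COc1c(CC=C(C)C)cc([C@H]2COc3cc(OCOC)ccc3C2=O)c(O)c1OCOC
F6 | step 8 | racemic 2-{2-chloro-2-[4-methoxy-3-(methoxymethoxy)-5-(3-methylbut-2-en-1-yl)-2-(prop-2-en-1-yloxy)phenyl]ethoxy}-4-(methoxymethoxy)benzaldehyde | O=Cc1ccc(OCOC)cc1OCC(Cl)c1cc(CC=C(C)C)c(OC)c(OCOC)c1OCC=C
F7 | step 8 | racemic 2-{2-[4-methoxy-3-(methoxymethoxy)-5-(3-methylbut-2-en-1-yl)-2-(prop-2-en-1-yloxy)phenyl]-2-[(4-methylphenyl)sulfonyl]ethoxy}-4-(methoxymethoxy)benzaldehyde | O=Cc1ccc(OCOC)cc1OCC(c1cc(CC=C(C)C)c(OC)c(OCOC)c1OCC=C)S(=O)(=O)c1ccc(C)cc1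
F8 | step 7 | racemic 2-chloro-1-[4-methoxy-3-(methoxymethoxy)-5-(3-methylbut-2-en-1-yl)-2-(prop-2-en-1-yloxy)phenyl]ethanol | COc1c(CC=C(C)C)cc(C(O)CCl)c(OCC=C)c1OCOC
F9 | step 7 | racemic tert-butyl{2-chloro-1-[4-methoxy-3-(methoxymethoxy)-5-(3-methylbut-2-en-1-yl)-2-(prop-2-en-1-yloxy)phenyl]ethoxy}dimethylsilane | COc1c(CC=C(C)C)cc(C(CCl)O[Si](C)(C)C(C)(C)C)c(OCC=C)c1OCOC
F10 | step 7 | racemic 2-{2-[tert-butyl(dimethyl)silyl]oxy-2-[4-methoxy-3-(methoxymethoxy)-5-(3-methylbut-2-en-1-yl)-2-(prop-2-en-1-yloxy)phenyl]ethoxy}-4-(methoxymethoxy)benzaldehyde | O=Cc1ccc(OCOC)cc1OCC(O[Si](C)(C)C(C)(C)C)c1cc(CC=C(C)C)c(OC)c(OCOC)c1OCC=C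
F11 | step 3 | 2-hydroxy-4-methoxy-3-(methoxymethoxy)-5-(prop-2-en-1-yl)benzaldehyde | C=CCc1cc(C=O)c(O)c(OCOC)c1OC
F0 | step 10 | none | none
A1 | alternative 1 | cis-fused C3–C4 epoxide of A2 (isoflav-3-ene oxide; 7-O-Boc, 2',3'-di-O-MOM, 5'-allyl) | C=CCc1cc([C@@]23COc4cc(OC(=O)OC(C)(C)C)ccc4[C@@H]2O3)c(OCOC)c(OCOC)c1OC
A2 | alternative 1 | tert-butyl 3-[4-methoxy-2,3-bis(methoxymethoxy)-5-(prop-2-en-1-yl)phenyl]-2H-chromen-7-yl carbonate | C=CCc1cc(C2=Cc3ccc(OC(=O)OC(C)(C)C)cc3OC2)c(OCOC)c(OCOC)c1OC
A3 | alternative 2 | (3R)-7-[tert-butyl(dimethyl)silyl]oxy-3-{2,3-bis[tert-butyl(dimethyl)silyloxy]-4-methoxy-5-(3-methylbut-2-en-1-yl)phenyl}-2,3-dihydro-4H-chromen-4-one | COc1c(CC=C(C)C)cc([C@@H]2COc3cc(O[Si](C)(C)C(C)(C)C)ccc3C2=O)c(O[Si](C)(C)C(C)(C)C)c1O[Si](C)(C)C(C)(C)C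
A4 | alternative 2 | (2R)-2-{2,3-bis[tert-butyl(dimethyl)silyloxy]-4-methoxy-5-(3-methylbut-2-en-1-yl)phenyl}-3-{3-[tert-butyl(dimethyl)silyloxy]phenoxy}propanoic acid | COc1c(CC=C(C)C)cc([C@H](COc2cccc(O[Si](C)(C)C(C)(C)C)c2)C(=O)O)c(O[Si](C)(C)C(C)(C)C)c1O[Si](C)(C)C(C)(C)C
A5 | alternative 3 | (3R)-7-(methoxymethoxy)-3-[4-methoxy-2,3-bis(methoxymethoxy)-5-(3-methylbut-2-en-1-yl)phenyl]-2,3-dihydro-4H-chromen-4-one | COc1c(CC=C(C)C)cc([C@@H]2COc3cc(OCOC)ccc3C2=O)c(OCOC)c1OCOC
A6 | alternative 3 | 1-[2-hydroxy-4-(methoxymethoxy)phenyl]-2-[4-methoxy-2,3-bis(methoxymethoxy)-5-(3-methylbut-2-en-1-yl)phenyl]prop-2-en-1-one | C=C(C(=O)c1ccc(OCOC)cc1O)c1cc(CC=C(C)C)c(OC)c(OCOC)c1OCOC
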